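**Numbering convention.** The ring atoms of the target are numbered C1 (carbonyl between the docosyl and methoxy carbons), C2 (docosyl), C3 (methyl), C4 (carbonyl), C5 (H), C6 (OCH3). Chain atoms of open-chain precursors carry the label of the ring atom they become.

## Analysis of the target

Compound 14 is a single six-membered carbocycle at the para-quinone oxidation level, 2-docosyl-6-methoxy-3-methyl-1,4-benzoquinone (C30H52O3). The ring carries four different groups: an unbranched C22 chain on C2, a methyl on C3, a hydrogen on C5 and a methoxy on C6. There is no stereocentre and no element of symmetry, so the whole problem is one of regiochemistry around the ring. The methoxyquinone is the sensitive part: it is a vinylogous ester on a redox-active, light- and base-sensitive ring, and nucleophiles displace the methoxy group at C6 by addition–elimination. It should therefore be formed at the very end. The docosyl chain makes every intermediate waxy and poorly soluble in polar or cold media, which matters for enolate chemistry and for aqueous oxidants. The strategy rests on the oxygens on C4 and C6 being meta to each other, with C2 bearing the chain. Read as C2–C3–C4–C5–C6–C1, the ring is a folded tetraketide built on a tricosanoyl starter: ketone carbons at C2, C4 and C6, the methyl on the carbon between the C2 and C4 ketones, and a carboxyl terminus on C1. The C1 oxygen is not part of this pattern, and it sits para to the C4 oxygen, where a phenol oxidation can place it.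

## Retrosynthetic reasoning

**14 to 13 (O–CH3 bond).** The methyl ether is cut first, because the methoxyquinone is the most fragile function and is best made last. Hydroxyquinone 13 is a vinylogous carboxylic acid, so an acid-catalysed esterification-type methylation should act on this one oxygen only. No other hydroxyl is present at that stage, so no chemoselectivity question arises.

**13 to 12 (C1 oxygen).** Removing the C1 oxygen and lowering the oxidation level leads to resorcinol 12, 5-docosyl-4-methylbenzene-1,3-diol. C1 is para to the C4 hydroxyl, while the other para position (C3, para to the C6 hydroxyl) is blocked by the methyl, so only one para-quinone can form. Oxidation that begins at the C6 hydroxyl and oxygenates C1 in the ortho sense converges on the same compound by tautomerism. What is gained is a resorcinol, whose 1,3-dioxygenation is exactly what a polyketide cyclisation delivers.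

**12 to 10 through 11 (C1–carboxyl bond).** A carboxyl is put back on C1 and tied to the C6 oxygen as an acetonide lactone, giving benzodioxinone 10. The carboxyl is the end of the polyketide chain: it makes C1 nucleophilic during ring construction and it masks the carboxyl terminus. It then leaves from exactly the carbon that must be free for the oxidation. In the forward direction the lactone is saponified to acid 11, which decarboxylates easily because the carboxyl sits ortho and para to hydroxyls.

**10 to 8 (C1–C2 ring bond, the key disconnection).** The aromatic ring is opened between C1 and C2 to give diketo-dioxinone 8. This is the only ring bond that joins an ester α-carbon to a ketone carbon, so it is the bond an aldol condensation makes. The ring problem of four different substituents becomes a chain problem in which each substituent's position is fixed by the order of the chain atoms. The forward reaction must close carbon on carbon, choose the C2 ketone, and dehydrate to the arene.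

**8 to 4 and 6 (C2–C3 bond).** The bond between the docosyl ketone carbon and the methyl-bearing carbon is a Claisen bond. Cutting it splits the molecule into the C23 acyl unit, used as imidazolide 6 (made from acid 5), and the small keto-dioxinone 4. The nucleophile is the more basic carbon of dianion 7, so the acylation takes place at C3 and not at C5.

**4 to 1 and 2 (C4–C5 bond).** Keto-dioxinone 4 comes from acylation of dienolate 3, derived from dioxinone 1, with acid chloride 2. Compound 1 supplies C1, C6, C5 and the carboxyl carbon. Compound 2 supplies C4, C3 and the C3 methyl.

## Alternatives that were turned down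

**Alternative 1:** The C2–docosyl and C3–methyl bonds are cut from a preformed oxygenated ring, the quinone monoketal A2 (3,4,4-trimethoxycyclohexa-2,5-dien-1-one). In the forward sense a copper-catalysed conjugate addition of docosylmagnesium bromide A3 to the unsubstituted enone carbon of A2 is followed by C-methylation of the enolate in the same flask. This gives the racemic trans ketone A1; ketal hydrolysis, enolisation and oxidation would then lead to 14.
- In its favour: the ring and all three oxygens are present from the start and the methoxy group is already differentiated. The sequence is about half as long as the chosen one and is convergent, so on step economy it is clearly stronger.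
- Against it: quinone monoketals tend to suffer 1,2-addition and electron-transfer reduction to the phenol with organocopper reagents. Magnesium enolates C-methylate slowly and equilibrate by proton transfer, so unmethylated and over-methylated material is likely. Adducts of type A1 lose a methoxy group and aromatise easily, possibly before methylation is complete. Two carbon–carbon bonds would have to form in one flask on a redox-labile substrate with a waxy C22 Grignard reagent at low temperature.
- Comparison: the chosen strategy spends more steps, but every carbon–carbon bond comes from carbonyl condensation, with positions fixed by chain connectivity.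

**Alternative 2:** The C2–C3 and C1–C6 bonds are cut in a [4+2] sense, giving a ketene-acetal diene A5 (taken here as 1,1-dimethoxy-3-(trimethylsilyloxy)penta-1,3-diene, supplying C3 to C6) and the nitroalkene A6 ((E)-1-nitrotetracos-1-ene, supplying C1 and C2). The cycloadduct would aromatise by elimination of the nitro group and of one methoxy group to the phenol A4 (3-docosyl-5-methoxy-2-methylphenol). A para-oxidation of A4 of the kind used in step 6 would give 14 directly.
- In its favour: the polarity of both partners fixes the regiochemistry. The two oxygens are differentiated from the outset, so no late methylation is needed; on this point it is stronger than the chosen route. The step count is comparable or slightly lower.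
- Against it: the nucleophilic terminus of A5 carries the methyl group, which slows the cycloaddition and makes the diene geometry matter. Dienes of this class hydrolyse readily. A6 is an unactivated aliphatic nitroalkene, a modest dienophile that tends to isomerise to the allylic nitro compound and to oligomerise under base. Aromatisation needs two eliminations in the right order, or a cyclohexenone or an open-chain Michael adduct results. A6 must also be built from the aldehyde oxidation level of 5 by a nitroaldol–dehydration sequence.
- Comparison: the chosen strategy offers storable intermediates and a ring closure with only one possible regiochemical outcome.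

**Alternative 3:** The ring is cut at C3–C4 and at C1–C2 into the four-carbon unit A9 (3-methoxycyclobut-3-ene-1,2-dione) and the alkenyl unit A10 ((pentacos-2-en-3-yl)lithium). Addition of A10 to the carbonyl of A9 next to the methoxy-bearing carbon would give the cyclobutenone adduct A8. On heating, A8 would open to a dienylketene, whose ketene carbon bonds to the methyl-bearing alkene carbon; tautomerisation gives the hydroquinone A7 (2-docosyl-6-methoxy-3-methylbenzene-1,4-diol), one mild oxidation away from 14.
- In its favour: this is the most direct of the four routes once the fragments exist. All oxygens and the methoxy group are in place, the ring expansion has only one regiochemical outcome, and the last oxidation is trivial. On step count after the fragments and on oxygen differentiation it is stronger than the chosen route.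
- Against it: A10 is a trisubstituted alkenyllithium with the metal on the carbon that bears the C22 chain. Its vinyl halide precursor is hard to make regiochemically pure, because hydrometalation of the internal alkyne and enolisation-based routes cannot tell the two flanking positions apart. The steps saved on the ring are therefore spent on the fragment. A9 needs a partial reduction of a squarate diester, and A8 is an acid-sensitive tertiary allylic alcohol.
- Comparison: the chosen strategy starts from three bulk chemicals and fixes every position by construction, without a regiochemically defined organometallic fragment.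

Key step: step 4

Remark on the chemistry: 8 and 9 are drawn as keto tautomers; the C3 methine of 8 and the two sp3 centres of 9 are racemic, labile and erased in step 4.

## Route

Step 1
Reactants: 1 2,2,6-trimethyl-4H-1,3-dioxin-4-one; 2 propionyl chloride
Product: 4 2,2-dimethyl-6-(2-oxobutyl)-4H-1,3-dioxin-4-one, via lithium dienolate 3 (not isolated)
Conditions: LiN(SiMe3)2 (commercial solution, 2 equiv), 1 (2 equiv), THF, −78 °C; then 2 (1 equiv), −78 °C; aq HCl quench
Reagents that add atoms: none
Why: γ-Deprotonation of the vinylogous ester gives dienolate 3, which is C-acylated at its exocyclic carbon by the acid chloride (Claisen-type acylation of a dioxinone dienolate, forming C4–C5). The second equivalent of 3 takes up the acidic proton of 4, which protects 4 from a second acylation; the excess 1 is recovered.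

Step 2
Reactants: 5 tricosanoic acid
Product: 6 1-(1H-imidazol-1-yl)tricosan-1-one (tricosanoyl imidazolide)
Conditions: 1,1'-carbonyldiimidazole, THF, 45 °C; cool, filter, wash with cold MeCN
Reagents that add atoms: 1,1'-carbonyldiimidazole, O=C(n1ccnc1)n1ccnc1
Why: Standard activation of a carboxylic acid as its N-acylimidazole with loss of CO2 and imidazole. The long-chain imidazolide should crystallise on cooling, which removes the imidazole that would otherwise consume base in step 3.

Step 3
Reactants: 4 2,2-dimethyl-6-(2-oxobutyl)-4H-1,3-dioxin-4-one; 6 1-(1H-imidazol-1-yl)tricosan-1-one
Product: 8 2,2-dimethyl-6-(3-methyl-2,4-dioxohexacosyl)-4H-1,3-dioxin-4-one, via dilithio dianion 7 (not isolated)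
Conditions: LiN(iPr)2 (commercial solution, 3.2 equiv), THF, −78 → −40 °C; then 6 in warm THF, −78 → −20 °C; cold aq HCl to pH 3
Reagents that add atoms: none
Why: Two equivalents of amide base remove first a proton of the doubly activated C5H2 and then one of the ethyl CH2. Dianion 7 reacts at this later-formed, more basic carbon with the acyl imidazolide (crossed Claisen condensation of a dianion, forming C2–C3), and the third equivalent covers the acidic methine of the new 1,3-diketone. Compound 8 is labile towards base and silica and is carried on crude.

Step 4
Reactants: 8 2,2-dimethyl-6-(3-methyl-2,4-dioxohexacosyl)-4H-1,3-dioxin-4-one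
Product: 10 5-docosyl-7-hydroxy-2,2,6-trimethyl-4H-1,3-benzodioxin-4-one, via aldol carbinol 9 (not isolated)
Conditions: Et3N, CH2Cl2, 23 °C; then 1 M HCl wash
Reagents that add atoms: none
Why: Triethylamine reversibly removes a proton from C5H2, between the C4 ketone and the vinylogous ester, giving a dienolate whose charge reaches the dioxinone α-carbon C1; C1 adds to the C2 (docosyl) ketone to form carbinol 9, E1cB loss of water across C2–C3 follows, and enolisation through C5 gives phenol 10. The closest known reaction type is the amine-mediated aldol cyclisation–aromatisation of diketo-dioxinones to acetonide-protected β-resorcylates, the laboratory counterpart of the fold used by alkylresorcinol- and orsellinate-forming polyketide synthases. The one ring closes in a 6-exo-trig aldol; with respect to the reacting ester dienolate it is 6-(enolexo)-exo-trig, since the C1=C(O−) unit lies outside the new ring while the C4 enol unit lies inside it, and this mode is allowed by Baldwin's rules for enolates. No stereocentre survives, because the C3 methine of 8 and both sp3 centres of 9 are flattened on aromatisation. The step needs carbon–carbon closure instead of oxygen closure, and the acetonide secures this by holding both the carboxyl and the C6 enol oxygen, so that neither a pyranone nor a free β-keto acid can form. It also needs the right carbonyl: attack of C1 on C2 is the only closure giving a six-membered ring that can aromatise, whereas attack on C4 would be four-membered and attack of C3 on the lactone carbonyl would build a quaternary centre reversibly. The C3 methyl lowers the enol content of the C2/C4 diketone, which should keep C2 electrophilic, but it also makes the C3 methine a competing, unproductive site of deprotonation, so the closure runs from the minor enolate.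

Step 5
Reactants: 10 5-docosyl-7-hydroxy-2,2,6-trimethyl-4H-1,3-benzodioxin-4-one
Product: 12 5-docosyl-4-methylbenzene-1,3-diol, via resorcylic acid 11 (not isolated)
Conditions: KOH, H2O–EtOH–1,4-dioxane, 90 °C, Ar; then HCl to pH 1, 100 °C
Reagents that add atoms: none
Why: Hydroxide opens the aryl ester of the acetonide (saponification), releasing acetone and the salicylate 11. On acidification and heating, 11 is protonated at C1, which is ortho and para to the hydroxyls, and loses CO2 (protodecarboxylation of a β-resorcylic acid). The oxygen taken up from hydroxide leaves again with CO2; air is excluded to protect the electron-rich resorcinolate.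

Step 6
Reactants: 12 5-docosyl-4-methylbenzene-1,3-diol
Product: 13 2-docosyl-6-hydroxy-3-methyl-1,4-benzoquinone (2-docosyl-6-hydroxy-3-methylcyclohexa-2,5-diene-1,4-dione)
Conditions: (KSO3)2NO, aq KH2PO4, THF–H2O, Bu4NHSO4 (cat.), 0 °C → rt
Reagents that add atoms: potassium nitrosodisulfonate (KSO3)2NO, [K+].[K+].[O]N(S(=O)(=O)[O-])S(=O)(=O)[O-]
Why: Teuber oxidation: one nitroxide abstracts the hydrogen of the C4 hydroxyl and a second couples at C1, the only unsubstituted position para to a hydroxyl, since C3 carries the methyl; loss of imidodisulfonate gives the para-quinone. Oxidation that starts from the C6 hydroxyl and reaches C1 gives the same compound through ortho-quinone to hydroxy-para-quinone tautomerism.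

Step 7
Reactants: 13 2-docosyl-6-hydroxy-3-methyl-1,4-benzoquinone
Product: 14 2-docosyl-6-methoxy-3-methyl-1,4-benzoquinone (target)
Conditions: MeOH–CHCl3, H2SO4 (cat.), 50 °C
Reagents that add atoms: methanol, CO
Why: The 2-hydroxy-1,4-quinone is a vinylogous carboxylic acid, so protonation, addition of methanol at C6 and loss of water (acid-catalysed vinylogous esterification) should give the methoxy-para-quinone, which is favoured over the isomeric ortho-quinone ether. C2 and C3 are fully substituted and C5 is the electron-rich α-carbon, so conjugate addition of methanol is not expected.

## Compound list

1 | 2,2,6-trimethyl-4H-1,3-dioxin-4-one | CC1=CC(=O)OC(C)(C)O1 | starting material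
2 | propionyl chloride | CCC(=O)Cl | starting material
3 | lithium 2,2-dimethyl-6-methylidene-6H-1,3-dioxin-4-olate (lithium dienolate of 1) | [Li+].C=C1C=C([O-])OC(C)(C)O1 | intermediate
4 | 2,2-dimethyl-6-(2-oxobutyl)-4H-1,3-dioxin-4-one | CCC(=O)CC1=CC(=O)OC(C)(C)O1 | intermediate
5 | tricosanoic acid | CCCCCCCCCCCCCCCCCCCCCCC(=O)O | starting material
6 | 1-(1H-imidazol-1-yl)tricosan-1-one | CCCCCCCCCCCCCCCCCCCCCCC(=O)n1ccnc1 | intermediate
7 | dilithium dianion of 4 (ketone enolate on the ethyl side plus dioxinone dienolate) | [Li+].[Li+].CC=C([O-])C=C1C=C([O-])OC(C)(C)O1 | intermediate
8 | 2,2-dimethyl-6-(3-methyl-2,4-dioxohexacosyl)-4H-1,3-dioxin-4-one (racemic, labile methine) | CCCCCCCCCCCCCCCCCCCCCCC(=O)C(C)C(=O)CC1=CC(=O)OC(C)(C)O1 | intermediate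
9 | 5-docosyl-5-hydroxy-2,2,6-trimethyl-5,6-dihydro-4H-1,3-benzodioxine-4,7(8H)-dione (racemic diastereomer mixture) | CCCCCCCCCCCCCCCCCCCCCCC1(O)C(C)C(=O)CC2=C1C(=O)OC(C)(C)O2 | intermediate
10 | 5-docosyl-7-hydroxy-2,2,6-trimethyl-4H-1,3-benzodioxin-4-one | CCCCCCCCCCCCCCCCCCCCCCc1c(C)c(O)cc2OC(C)(C)OC(=O)c12 | intermediate
11 | 2-docosyl-4,6-dihydroxy-3-methylbenzoic acid | CCCCCCCCCCCCCCCCCCCCCCc1c(C)c(O)cc(O)c1C(=O)O | intermediate
12 | 5-docosyl-4-methylbenzene-1,3-diol | CCCCCCCCCCCCCCCCCCCCCCc1cc(O)cc(O)c1C | intermediate
13 | 2-docosyl-6-hydroxy-3-methyl-1,4-benzoquinone | CCCCCCCCCCCCCCCCCCCCCCC1=C(C)C(=O)C=C(O)C1=O | intermediate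
14 | 2-docosyl-6-methoxy-3-methyl-1,4-benzoquinone | CCCCCCCCCCCCCCCCCCCCCCC1=C(C)C(=O)C=C(OC)C1=O | target

## Step count and risk

Total step count: 7. Longest linear sequence: 6 steps (1, 3, 4, 5, 6, 7 from compound 1; equally 2 to 7 from compound 5).

**Step 4 (key step).** The ring closure may be slow or stop at the carbinol stage. The amine removes the C3 methine proton in competition with the C5 protons, which gives an enolate that cannot close productively, and the C2 ketone is α-branched and shielded by the chain. Long exposure to base may also cause retro-Claisen cleavage of the 2-methyl-1,3-diketone. Fallback, setting out from 8: thermolysis in toluene at 110 °C with methanol (retro-[4+2] loss of acetone and trapping of the acyl ketene) would give methyl 6-methyl-3,5,7-trioxononacosanoate F1. Cs2CO3 in methanol followed by methanolic HCl would perform the same aldol condensation and dehydration on the open-chain ester, giving methyl 2-docosyl-4,6-dihydroxy-3-methylbenzoate F2. Saponification of F2 with KOH under the conditions of step 5 rejoins the route at acid 11 and so at 12.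

**Step 3.** Proton transfer from the acidic product to unreacted dianion may leave conversion incomplete. O-acylation, double addition to the imidazolide, and precipitation of the C23 electrophile in cold THF are further risks. Fallback, setting out from 4 and 6: partial reduction of 6 with LiAlH4 in THF at −20 °C would give tricosanal F3. Aldol addition of dianion 7 (from 4) to F3 has a more reactive electrophile and no acidic product, and would give 6-(4-hydroxy-3-methyl-2-oxohexacosyl)-2,2-dimethyl-4H-1,3-dioxin-4-one F4 as a mixture of racemic diastereomers. Oxidation of F4 with Dess–Martin periodinane comes back to the route at 8.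

**Step 6.** The oxidation may be slow and incomplete in the two-phase medium, because the substrate is waxy and the nitroxide decays in solution. Oxygenation at C5 between the two hydroxyls and oxidative coupling of phenoxyl radicals are further risks. Fallback, setting out from 12: Vilsmeier–Haack formylation (POCl3, DMF) at C1, para to the C4 hydroxyl, would give 2-docosyl-4,6-dihydroxy-3-methylbenzaldehyde F5. Dakin oxidation (H2O2, NaOH) would turn the formyl group into a hydroxyl, giving 6-docosyl-5-methylbenzene-1,2,4-triol F6. Oxidation of F6 with air in neutral buffer or with FeCl3 comes back to the route at 13.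

**Step 7.** The acid-catalysed exchange may stop short of full conversion at equilibrium. It may also be accompanied by ketalisation at C4, by methylation in the ortho-quinone tautomer, or by acid-promoted decomposition of the quinone. Fallback, setting out from 13: reduction with Na2S2O4 would give the triol 6-docosyl-5-methylbenzene-1,2,4-triol F6. Exhaustive methylation with (CH3O)2SO2 and K2CO3 in acetone under argon would give 3-docosyl-1,2,5-trimethoxy-4-methylbenzene F7. Oxidative demethylation with (NH4)2Ce(NO3)6 in MeCN–H2O removes the para-related methyl ethers at C1 and C4 and keeps the C6 methoxy group, so the route is rejoined at 14.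

## Further compounds

F1 | step 4 | methyl 6-methyl-3,5,7-trioxononacosanoate | CCCCCCCCCCCCCCCCCCCCCCC(=O)C(C)C(=O)CC(=O)CC(=O)OC
F2 | step 4 | methyl 2-docosyl-4,6-dihydroxy-3-methylbenzoate | CCCCCCCCCCCCCCCCCCCCCCc1c(C)c(O)cc(O)c1C(=O)OC
F3 | step 3 | tricosanal | CCCCCCCCCCCCCCCCCCCCCCC=O
F4 | step 3 | 6-(4-hydroxy-3-methyl-2-oxohexacosyl)-2,2-dimethyl-4H-1,3-dioxin-4-one (racemic diastereomer mixture) | CCCCCCCCCCCCCCCCCCCCCCC(O)C(C)C(=O)CC1=CC(=O)OC(C)(C)O1
F5 | step 6 | 2-docosyl-4,6-dihydroxy-3-methylbenzaldehyde | CCCCCCCCCCCCCCCCCCCCCCc1c(C)c(O)cc(O)c1C=O
F6 | step 6 | 6-docosyl-5-methylbenzene-1,2,4-triol | CCCCCCCCCCCCCCCCCCCCCCc1c(C)c(O)cc(O)c1O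
F7 | step 7 | 3-docosyl-1,2,5-trimethoxy-4-methylbenzene | CCCCCCCCCCCCCCCCCCCCCCc1c(C)c(OC)cc(OC)c1OC
A1 | alternative 1 | rac-trans-5-docosyl-3,4,4-trimethoxy-6-methylcyclohex-2-en-1-one (one enantiomer drawn) | O=C1C=C(OC)C(OC)(OC)[C@@H](CCCCCCCCCCCCCCCCCCCCCC)[C@@H]1C
A2 | alternative 1 | 3,4,4-trimethoxycyclohexa-2,5-dien-1-one | O=C1C=CC(OC)(OC)C(OC)=C1
A3 | alternative 1 | docosylmagnesium bromide | CCCCCCCCCCCCCCCCCCCCCC[Mg]Br
A4 | alternative 2 | 3-docosyl-5-methoxy-2-methylphenol | CCCCCCCCCCCCCCCCCCCCCCc1cc(OC)cc(O)c1C
A5 | alternative 2 | 1,1-dimethoxy-3-(trimethylsilyloxy)penta-1,3-diene | COC(OC)=CC(O[Si](C)(C)C)=CC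
A6 | alternative 2 | (E)-1-nitrotetracos-1-ene | CCCCCCCCCCCCCCCCCCCCCC/C=C/[N+](=O)[O-]
A7 | alternative 3 | 2-docosyl-6-methoxy-3-methylbenzene-1,4-diol | CCCCCCCCCCCCCCCCCCCCCCc1c(C)c(O)cc(OC)c1O
A8 | alternative 3 | 4-hydroxy-3-methoxy-4-(pentacos-2-en-3-yl)cyclobut-2-en-1-one (racemic) | CCCCCCCCCCCCCCCCCCCCCCC(=CC)C1(O)C(OC)=CC1=O
A9 | alternative 3 | 3-methoxycyclobut-3-ene-1,2-dione | COC1=CC(=O)C1=O
A10 | alternative 3 | (pentacos-2-en-3-yl)lithium | [Li]C(=CC)CCCCCCCCCCCCCCCCCCCCCC
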